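The route rests on cutting the cis-dioxane fused to ring B at two bonds: O–C7′, where C7′ carries ring C and hangs on the ring B oxygen para to the ring A junction, and the aryl C–O bond to the oxygen on C8′ (the CH2OH carbon, meta position). This cis array is a trans (2S,3S)-arylglycidyl ether inverted once at C7′, so a ring B bromophenol opens the epoxide at its benzylic carbon and copper then arylates the freed C8′ alkoxide at the ortho C–Br bond, closing the ring in one flask. The precursor is the trans ring A benzodioxane ester bearing a 3-bromo-4-hydroxyphenyl group.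

Key step: step 12

Remark: ring A carries the enal, ring B is central, ring C is the catechol, and C7/C8 and C7′/C8′ are the dioxane carbons on rings A and B; both primary alcohols are carried as triisopropylsilyl ethers, because a smaller silyl group next to the C8′ alkoxide of the key step could migrate from oxygen to oxygen; all starting materials are assumed to be catalogue compounds.

**Ring A / ring B fragment (steps 1–7)**

Step 1
Reactants: 1 3-bromo-4-hydroxybenzaldehyde
Product: 2 4-(allyloxy)-3-bromobenzaldehyde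
Conditions: allyl bromide, K2CO3, DMF, rt
Reagents that add atoms: allyl bromide, C=CCBr
Why: Williamson etherification of the acidic bromophenol; the allyl ether should survive the boron aldol, borohydride, silylation and hot carbonate/copper of steps 3 to 6 and is later removed by zerovalent palladium without touching the aryl bromide.

Step 2
Reactants: 3 methyl 4-hydroxy-3-iodobenzoate; 4 (4R)-4-benzyl-3-(chloroacetyl)-1,3-oxazolidin-2-one
Product: 5 ring A aryloxyacetyl imide
Conditions: K2CO3, MeCN, rt to 40 °C
Reagents that add atoms: none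
Why: Williamson-type SN2 displacement at the strongly activated α-chloro imide by the weakly basic phenoxide, which should prefer the α-carbon to the imide carbonyl; it places the oxygen para to the ester on the future C8 and keeps the ortho iodide for ring closure.

Step 3
Reactants: 5 ring A aryloxyacetyl imide; 2 4-(allyloxy)-3-bromobenzaldehyde
Product: 7 (2R,3S)-syn-aldol imide, via Z boron enolate 6 (not isolated)
Conditions: Bu2BOTf, iPr2NEt, CH2Cl2, 0 °C; then 2, −78 to 0 °C; pH 7 buffer, MeOH, H2O2, 0 °C
Reagents that add atoms: none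
Why: Evans syn glycolate aldol, in which the Z dibutylboron enolate reacts through a Zimmerman–Traxler chair and the (R)-benzyl group of the auxiliary shields one enolate face, so that the (2R,3S) adduct should form, fixing the later C8 as S and C7 as S.

Step 4
Reactants: 7 (2R,3S)-syn-aldol imide
Product: 8 (1S,2S)-threo 1,3-diol
Conditions: NaBH4, THF/H2O (4:1), 0 °C to rt
Reagents that add atoms: none
Why: reductive cleavage of the N-acyloxazolidinone by borohydride is much faster than attack on the methyl benzoate, so the auxiliary is released and the primary carbinol formed without touching either stereocentre.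

Step 5
Reactants: 8 (1S,2S)-threo 1,3-diol
Product: 9 primary triisopropylsilyl ether with free benzylic hydroxyl
Conditions: iPr3SiCl, imidazole, DMF, 0 °C to rt
Reagents that add atoms: triisopropylsilyl chloride, CC(C)[Si](Cl)(C(C)C)C(C)C
Why: silylation with the bulky chlorosilane is selective for the primary over the hindered secondary benzylic hydroxyl, which stays free for ring closure.

Step 6
Reactants: 9 primary triisopropylsilyl ether with free benzylic hydroxyl
Product: 10 trans ring A dioxane carrying the 4-(allyloxy)-3-bromophenyl group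
Conditions: CuI (10 mol %), 1,10-phenanthroline (20 mol %), Cs2CO3, toluene, 100 °C
Reagents that add atoms: none
Why: intramolecular Ullmann-type etherification, in which the copper alkoxide of the C7 hydroxyl displaces the ortho iodide of ring A and closes the six-membered ring with retention at C7 and C8, so the threo array becomes the trans (2S,3S) dioxane, while the ring B bromide is far less reactive towards copper and cannot reach the alkoxide in a sensible ring.

Step 7
Reactants: 10 trans ring A dioxane carrying the 4-(allyloxy)-3-bromophenyl group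
Product: 11 trans ring A dioxane carrying the 3-bromo-4-hydroxyphenyl group
Conditions: Pd(PPh3)4 (5 mol %), N-methylaniline, THF, rt
Reagents that add atoms: none
Why: Tsuji–Trost-type deallylation, in which zerovalent palladium ionises the aryl allyl ether at room temperature, where oxidative addition to the aryl bromide is negligible, and the weakly basic aniline traps the allyl fragment so that the para-hydroxybenzyl aryl ether never meets phenoxide-forming conditions.

**Ring C epoxide (steps 8–11)**

Step 8
Reactants: 12 caffeic acid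
Product: 13 allyl (E)-3-[3,4-bis(allyloxy)phenyl]prop-2-enoate
Conditions: allyl bromide (3.5 equiv), K2CO3, DMF, rt to 40 °C
Reagents that add atoms: allyl bromide, C=CCBr
Why: exhaustive Williamson and carboxylate alkylation protects both phenols and turns the acid into an ester in one operation, with the E double bond untouched.

Step 9
Reactants: 13 allyl (E)-3-[3,4-bis(allyloxy)phenyl]prop-2-enoate
Product: 14 (E)-3-[3,4-bis(allyloxy)phenyl]prop-2-en-1-ol
Conditions: iBu2AlH, CH2Cl2, −78 to 0 °C
Reagents that add atoms: none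
Why: iBu2AlH reduces cinnamate esters in the 1,2 sense to the E allylic alcohol and leaves aryl allyl ethers alone.

Step 10
Reactants: 14 (E)-3-[3,4-bis(allyloxy)phenyl]prop-2-en-1-ol
Product: 15 (2S,3S)-epoxy alcohol
Conditions: Ti(OiPr)4 (10 mol %), L-(+)-diisopropyl tartrate (12 mol %), tBuOOH, 4 Å molecular sieves, CH2Cl2, −20 °C
Reagents that add atoms: tert-butyl hydroperoxide, CC(C)(C)OO
Why: Sharpless asymmetric epoxidation, in which the titanium complex of the L-(+)-tartrate delivers oxygen to the face of the E allylic alcohol that gives the (2S,3S) epoxide, and the allyl ether alkenes stay untouched because they have no hydroxyl to bind titanium.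

Step 11
Reactants: 15 (2S,3S)-epoxy alcohol
Product: 16 (2S,3S)-epoxide of the ring C cinnamyl silyl ether
Conditions: iPr3SiCl, imidazole, DMAP (cat.), CH2Cl2, 0 °C to rt
Reagents that add atoms: triisopropylsilyl chloride, CC(C)[Si](Cl)(C(C)C)C(C)C
Why: imidazole-buffered silylation protects the primary hydroxyl under non-acidic conditions that spare the electron-rich aryl epoxide, and it rules out Payne rearrangement in the key step.

**Key step and endgame (steps 12–17)**

Step 12
Reactants: 11 trans ring A dioxane carrying the 3-bromo-4-hydroxyphenyl group; 16 (2S,3S)-epoxide of the ring C cinnamyl silyl ether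
Product: 18 protected bis-benzodioxane methyl ester, via erythro hydroxy ether 17 (not isolated)
Conditions: Cs2CO3 (2.5 equiv), DMF, 60–70 °C; then CuI (20 mol %), 1,10-phenanthroline (40 mol %), 110 °C
Reagents that add atoms: none
Why: The caesium phenoxide of 11 attacks the benzylic carbon of 16 in an SN2 opening with inversion to give the erythro alkoxide of 17, whose C8′ oxygen is then bound by monovalent copper and coupled with the ortho C–Br bond of ring B. Both events are known reaction types for 2-halophenols and epoxides, namely base-mediated phenol opening of 3-arylglycidyl ethers at the benzylic carbon and Ullmann-type intramolecular O-arylation to 1,4-benzodioxanes. The one new ring, the six-membered dioxane on ring B, closes by aryl C–O bond formation from the secondary alkoxide onto the ortho carbon (formally 6-exo at the aryl carbon) with retention at C8′. C7′ is the stereocentre set here and the epoxide alone controls it: backside attack turns the (3S) benzylic carbon into (7′R) while C8′ keeps its (S) configuration, so the ring should emerge cis. The step needs benzylic regioselectivity without ionisation, which the aryl group (activation of C3), the CH2OSi group (inductive and steric deactivation of C2) and the absence of any Lewis acid until the epoxide is consumed (CuI goes in only then) should secure, while 11 offers a single phenol and carries its bromide on the very carbon that must receive the second oxygen. The triisopropylsilyl group is far less prone to O-to-O migration at the C8′ alkoxide than a smaller silyl group, and any reversible quinone-methide opening of the ring A dioxane of 11 should reclose to the more stable trans isomer.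

Step 13
Reactants: 18 protected bis-benzodioxane methyl ester
Product: 19 ring A benzylic alcohol
Conditions: iBu2AlH, CH2Cl2, −78 to 0 °C
Reagents that add atoms: none
Why: hydride reduction of the methyl benzoate to the benzylic alcohol, to which silyl ethers, allyl ethers and both dioxanes are inert.

Step 14
Reactants: 19 ring A benzylic alcohol
Product: 20 ring A aldehyde
Conditions: MnO2, CH2Cl2, rt
Reagents that add atoms: none
Why: MnO2 oxidation is selective for the benzylic alcohol, stops at the aldehyde and runs under neutral conditions.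

Step 15
Reactants: 20 ring A aldehyde
Product: 21 protected E-enal
Conditions: Ph3P=CHCHO (1.3 equiv), toluene, 80 °C
Reagents that add atoms: (triphenylphosphoranylidene)acetaldehyde, O=CC=P(c1ccccc1)(c1ccccc1)c1ccccc1
Why: Wittig olefination with the stabilised formylmethylene ylide should give the E enal directly, and the small excess of ylide keeps a second homologation down.

Step 16
Reactants: 21 protected E-enal
Product: 22 bis(allyl) ether diol
Conditions: HF·pyridine, pyridine, THF, 0 °C to rt
Reagents that add atoms: none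
Why: fluoride-driven Si–O cleavage in a pyridine-buffered medium removes both primary silyl ethers without harming the enal, the allyl ethers or the benzylic aryl ethers.

Step 17
Reactants: 22 bis(allyl) ether diol
Product: 23 CNP0302404.1
Conditions: Pd(PPh3)4 (10 mol %), N-methylaniline, degassed THF, rt
Reagents that add atoms: none
Why: Tsuji–Trost-type deallylation by zerovalent palladium with a weakly basic aniline as allyl acceptor frees the catechol at room temperature under nearly neutral conditions, so the enal should survive and the cis C7′ aryl ether para to the new phenol should not epimerise through a quinone methide.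

**Compound list**

1 | 3-bromo-4-hydroxybenzaldehyde | O=Cc1ccc(O)c(Br)c1 | starting material
2 | 4-(allyloxy)-3-bromobenzaldehyde | O=Cc1ccc(OCC=C)c(Br)c1 | intermediate
3 | methyl 4-hydroxy-3-iodobenzoate | COC(=O)c1ccc(O)c(I)c1 | starting material
4 | (4R)-4-benzyl-3-(chloroacetyl)-1,3-oxazolidin-2-one | O=C(CCl)N1C(=O)OC[C@H]1Cc1ccccc1 | starting material
5 | methyl 4-{2-[(4R)-4-benzyl-2-oxo-1,3-oxazolidin-3-yl]-2-oxoethoxy}-3-iodobenzoate | COC(=O)c1ccc(OCC(=O)N2C(=O)OC[C@H]2Cc2ccccc2)c(I)c1 | intermediate
6 | Z di-n-butylboron enolate of 5 (formed in the flask, not isolated) | COC(=O)c1ccc(O/C=C(\OB(CCCC)CCCC)N2C(=O)OC[C@H]2Cc2ccccc2)c(I)c1 | intermediate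
7 | methyl 4-{[(2R,3S)-3-[4-(allyloxy)-3-bromophenyl]-1-[(4R)-4-benzyl-2-oxo-1,3-oxazolidin-3-yl]-3-hydroxy-1-oxopropan-2-yl]oxy}-3-iodobenzoate | COC(=O)c1ccc(O[C@@H](C(=O)N2C(=O)OC[C@H]2Cc2ccccc2)[C@@H](O)c2ccc(OCC=C)c(Br)c2)c(I)c1 | intermediate
8 | methyl 4-{[(1S,2S)-1-[4-(allyloxy)-3-bromophenyl]-1,3-dihydroxypropan-2-yl]oxy}-3-iodobenzoate | COC(=O)c1ccc(O[C@@H](CO)[C@@H](O)c2ccc(OCC=C)c(Br)c2)c(I)c1 | intermediate
9 | methyl 4-{[(1S,2S)-1-[4-(allyloxy)-3-bromophenyl]-1-hydroxy-3-[(triisopropylsilyl)oxy]propan-2-yl]oxy}-3-iodobenzoate | COC(=O)c1ccc(O[C@@H](CO[Si](C(C)C)(C(C)C)C(C)C)[C@@H](O)c2ccc(OCC=C)c(Br)c2)c(I)c1 | intermediate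
10 | methyl (2S,3S)-3-[4-(allyloxy)-3-bromophenyl]-2-{[(triisopropylsilyl)oxy]methyl}-2,3-dihydro-1,4-benzodioxine-6-carboxylate (trans) | COC(=O)c1ccc2c(c1)O[C@@H](c1ccc(OCC=C)c(Br)c1)[C@H](CO[Si](C(C)C)(C(C)C)C(C)C)O2 | intermediate
11 | methyl (2S,3S)-3-(3-bromo-4-hydroxyphenyl)-2-{[(triisopropylsilyl)oxy]methyl}-2,3-dihydro-1,4-benzodioxine-6-carboxylate (trans; precursor of the key step) | COC(=O)c1ccc2c(c1)O[C@@H](c1ccc(O)c(Br)c1)[C@H](CO[Si](C(C)C)(C(C)C)C(C)C)O2 | intermediate
12 | caffeic acid, (E)-3-(3,4-dihydroxyphenyl)prop-2-enoic acid | O=C(O)/C=C/c1ccc(O)c(O)c1 | starting material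
13 | allyl (E)-3-[3,4-bis(allyloxy)phenyl]prop-2-enoate | C=CCOC(=O)/C=C/c1ccc(OCC=C)c(OCC=C)c1 | intermediate
14 | (E)-3-[3,4-bis(allyloxy)phenyl]prop-2-en-1-ol | OC/C=C/c1ccc(OCC=C)c(OCC=C)c1 | intermediate
15 | [(2S,3S)-3-[3,4-bis(allyloxy)phenyl]oxiran-2-yl]methanol | OC[C@@H]1O[C@H]1c1ccc(OCC=C)c(OCC=C)c1 | intermediate
16 | {[(2S,3S)-3-[3,4-bis(allyloxy)phenyl]oxiran-2-yl]methoxy}triisopropylsilane (precursor of the key step) | CC(C)[Si](C(C)C)(C(C)C)OC[C@@H]1O[C@H]1c1ccc(OCC=C)c(OCC=C)c1 | intermediate
17 | methyl (2S,3S)-3-{3-bromo-4-[(1R,2S)-1-[3,4-bis(allyloxy)phenyl]-2-hydroxy-3-[(triisopropylsilyl)oxy]propoxy]phenyl}-2-{[(triisopropylsilyl)oxy]methyl}-2,3-dihydro-1,4-benzodioxine-6-carboxylate (erythro; formed in the flask, not isolated) | COC(=O)c1ccc2c(c1)O[C@@H](c1ccc(O[C@H](c3ccc(OCC=C)c(OCC=C)c3)[C@@H](O)CO[Si](C(C)C)(C(C)C)C(C)C)c(Br)c1)[C@H](CO[Si](C(C)C)(C(C)C)C(C)C)O2 | intermediate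
18 | methyl (2S,3S)-3-[(2R,3S)-2-[3,4-bis(allyloxy)phenyl]-3-{[(triisopropylsilyl)oxy]methyl}-2,3-dihydro-1,4-benzodioxin-6-yl]-2-{[(triisopropylsilyl)oxy]methyl}-2,3-dihydro-1,4-benzodioxine-6-carboxylate | COC(=O)c1ccc2c(c1)O[C@@H](c1ccc3c(c1)O[C@@H](CO[Si](C(C)C)(C(C)C)C(C)C)[C@@H](c1ccc(OCC=C)c(OCC=C)c1)O3)[C@H](CO[Si](C(C)C)(C(C)C)C(C)C)O2 | intermediate
19 | benzylic alcohol corresponding to 18 (CO2Me replaced by CH2OH) | OCc1ccc2c(c1)O[C@@H](c1ccc3c(c1)O[C@@H](CO[Si](C(C)C)(C(C)C)C(C)C)[C@@H](c1ccc(OCC=C)c(OCC=C)c1)O3)[C@H](CO[Si](C(C)C)(C(C)C)C(C)C)O2 | intermediate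
20 | aldehyde corresponding to 18 (CO2Me replaced by CHO) | O=Cc1ccc2c(c1)O[C@@H](c1ccc3c(c1)O[C@@H](CO[Si](C(C)C)(C(C)C)C(C)C)[C@@H](c1ccc(OCC=C)c(OCC=C)c1)O3)[C@H](CO[Si](C(C)C)(C(C)C)C(C)C)O2 | intermediate
21 | (E)-3-{(2S,3S)-3-[(2R,3S)-2-[3,4-bis(allyloxy)phenyl]-3-{[(triisopropylsilyl)oxy]methyl}-2,3-dihydro-1,4-benzodioxin-6-yl]-2-{[(triisopropylsilyl)oxy]methyl}-2,3-dihydro-1,4-benzodioxin-6-yl}prop-2-enal | O=C/C=C/c1ccc2c(c1)O[C@@H](c1ccc3c(c1)O[C@@H](CO[Si](C(C)C)(C(C)C)C(C)C)[C@@H](c1ccc(OCC=C)c(OCC=C)c1)O3)[C@H](CO[Si](C(C)C)(C(C)C)C(C)C)O2 | intermediate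
22 | (E)-3-{(2S,3S)-3-[(2R,3S)-2-[3,4-bis(allyloxy)phenyl]-3-(hydroxymethyl)-2,3-dihydro-1,4-benzodioxin-6-yl]-2-(hydroxymethyl)-2,3-dihydro-1,4-benzodioxin-6-yl}prop-2-enal | O=C/C=C/c1ccc2c(c1)O[C@@H](c1ccc3c(c1)O[C@@H](CO)[C@@H](c1ccc(OCC=C)c(OCC=C)c1)O3)[C@H](CO)O2 | intermediate
23 | CNP0302404.1, (E)-3-{(2S,3S)-3-[(2R,3S)-2-(3,4-dihydroxyphenyl)-3-(hydroxymethyl)-2,3-dihydro-1,4-benzodioxin-6-yl]-2-(hydroxymethyl)-2,3-dihydro-1,4-benzodioxin-6-yl}prop-2-enal | O=C/C=C/c1ccc2c(c1)O[C@@H](c1ccc3c(c1)O[C@@H](CO)[C@@H](c1ccc(O)c(O)c1)O3)[C@H](CO)O2 | target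

**Step count and risk**

Total step count: 17. Longest linear sequence: 12 (steps 2, 3, 4, 5, 6, 7, 12, 13, 14, 15, 16, 17).

The three steps most likely to fail, each with a fallback:

Step 12. The phenoxide of 11 sits para to the C7 benzylic aryl ether, so during the slow epoxide opening it may expel the ring A aryloxide to a quinone methide, with erosion at C7 or interception by other nucleophiles. The copper closure onto the aryl bromide may also stall, so that protodebromination takes over. The fallback moves the annulation to the simple bromophenol and builds ring A afterwards. It sets out from 1, 16 and 5. Phenol 1 is heated with 16 and Cs2CO3 in DMF at 70 °C and 4-{(1R,2S)-1-[3,4-bis(allyloxy)phenyl]-2-hydroxy-3-[(triisopropylsilyl)oxy]propoxy}-3-bromobenzaldehyde F1 is isolated. A separate palladium-catalysed intramolecular etherification (Pd(OAc)2, 2-(di-tert-butylphosphino)-1,1′-binaphthyl, Cs2CO3, toluene, 70 °C) then closes the cis ring to (2R,3S)-2-[3,4-bis(allyloxy)phenyl]-3-{[(triisopropylsilyl)oxy]methyl}-2,3-dihydro-1,4-benzodioxine-6-carbaldehyde F2. This aldehyde takes the place of 2 in the aldol with enolate 6 generated from 5, to give the (2R,3S) syn aldol imide F3. NaBH4 in THF/H2O gives the (1S,2S) diol F4, and iPr3SiCl with imidazole gives the primary silyl ether F5. The copper closure of step 6 (CuI, 1,10-phenanthroline, Cs2CO3, toluene, 100 °C) on the ring A iodide then delivers 18, where the route is rejoined. No free para-hydroxybenzyl ether is ever heated with base on this path.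

Step 10. The electron-rich aryl epoxy alcohol may be ionised at its benzylic carbon by the titanium Lewis acid during reaction or work-up, with ring opening and loss of material or of enantiomeric purity. The fallback sets out from 14. It is silylated first (iPr3SiCl, imidazole, CH2Cl2) to (E)-3-[3,4-bis(allyloxy)phenyl]prop-2-en-1-yl triisopropylsilyl ether F6. This is epoxidised by the dioxirane of the L-series enantiomer of the fructose-derived Shi ketone (KHSO5, K2CO3 buffer of pH about 10.5, MeCN/dimethoxymethane, 0 °C). Shi epoxidation of the trans alkene under basic conditions should give 16 directly, where the route is rejoined; the electron-poor terminal allyl ether alkenes react far more slowly.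

Step 2. Attack of the phenoxide at the imide carbonyl (acyl transfer with loss of the auxiliary, or opening of the oxazolidinone ring) may compete with O-alkylation. The fallback sets out from 3. Alkylation with tert-butyl bromoacetate (K2CO3, DMF, rt) gives tert-butyl [2-iodo-4-(methoxycarbonyl)phenoxy]acetate F7. CF3CO2H in CH2Cl2 gives [2-iodo-4-(methoxycarbonyl)phenoxy]acetic acid F8. Pivaloyl chloride and Et3N in THF at −20 °C give the pivaloyl mixed anhydride F9, which acylates (R)-4-benzyl-1,3-oxazolidin-2-one in the presence of LiCl to give 5, where the route is rejoined.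

Further compounds
F1 | step 12 | 4-{(1R,2S)-1-[3,4-bis(allyloxy)phenyl]-2-hydroxy-3-[(triisopropylsilyl)oxy]propoxy}-3-bromobenzaldehyde | O=Cc1ccc(O[C@H](c2ccc(OCC=C)c(OCC=C)c2)[C@@H](O)CO[Si](C(C)C)(C(C)C)C(C)C)c(Br)c1
F2 | step 12 | (2R,3S)-2-[3,4-bis(allyloxy)phenyl]-3-{[(triisopropylsilyl)oxy]methyl}-2,3-dihydro-1,4-benzodioxine-6-carbaldehyde | O=Cc1ccc2c(c1)O[C@@H](CO[Si](C(C)C)(C(C)C)C(C)C)[C@@H](c1ccc(OCC=C)c(OCC=C)c1)O2
F3 | step 12 | (2R,3S) syn aldol imide of 5 and F2 | COC(=O)c1ccc(O[C@@H](C(=O)N2C(=O)OC[C@H]2Cc2ccccc2)[C@@H](O)c2ccc3c(c2)O[C@@H](CO[Si](C(C)C)(C(C)C)C(C)C)[C@@H](c2ccc(OCC=C)c(OCC=C)c2)O3)c(I)c1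
F4 | step 12 | (1S,2S) 1,3-diol from F3 | COC(=O)c1ccc(O[C@@H](CO)[C@@H](O)c2ccc3c(c2)O[C@@H](CO[Si](C(C)C)(C(C)C)C(C)C)[C@@H](c2ccc(OCC=C)c(OCC=C)c2)O3)c(I)c1
F5 | step 12 | primary triisopropylsilyl ether of F4 | COC(=O)c1ccc(O[C@@H](CO[Si](C(C)C)(C(C)C)C(C)C)[C@@H](O)c2ccc3c(c2)O[C@@H](CO[Si](C(C)C)(C(C)C)C(C)C)[C@@H](c2ccc(OCC=C)c(OCC=C)c2)O3)c(I)c1
F6 | step 10 | (E)-3-[3,4-bis(allyloxy)phenyl]prop-2-en-1-yl triisopropylsilyl ether | CC(C)[Si](C(C)C)(C(C)C)OC/C=C/c1ccc(OCC=C)c(OCC=C)c1
F7 | step 2 | tert-butyl [2-iodo-4-(methoxycarbonyl)phenoxy]acetate | COC(=O)c1ccc(OCC(=O)OC(C)(C)C)c(I)c1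
F8 | step 2 | [2-iodo-4-(methoxycarbonyl)phenoxy]acetic acid | COC(=O)c1ccc(OCC(=O)O)c(I)c1
F9 | step 2 | [2-iodo-4-(methoxycarbonyl)phenoxy]acetic pivalic anhydride | COC(=O)c1ccc(OCC(=O)OC(=O)C(C)(C)C)c(I)c1
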